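I had to choose a charge for the next run. The choice was between Sunday's and Tuesday's recipes, and I wanted to know whether Tuesday's heavier charge would buy a better split between target and its isomer.

| flask | substrate | reagent | remark | time |
|---|---|---|---|---|
| noon | 0.20 M | 0.29 M | run made earlier |  |
| summer | 0.20 M | 1.1 M | run made earlier |  |
| winter | 0.43 M | 0.24 M | run made earlier |  |
| Sunday's | 0.20 M | 0.240 M |  | 12 d |
| Tuesday's | 0.60 M | 1.00 M |  | 12 d |

| run | time / d | target / % | isomer of the product / % |
|---|---|---|---|
| noon | 2.50 | 36 | 31 |
| noon | 5.00 | 44 | 43 |
| noon | 8.00 | 48 | 52 |
| noon | 10.0 | 49 | 47 |
| noon | 12.0 | 48 | 47 |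
| summer | 1.04 | 52 | 39 |
| summer | 3.00 | 50 | 49 |
| summer | 6.00 | 50 | 49 |
| summer | 8.00 | 52 | 49 |
| summer | 12.0 | 54 | 49 |
| winter | 2.50 | 25 | 23 |
| winter | 5.00 | 28 | 27 |
| winter | 8.00 | 28 | 28 |
| winter | 10.0 | 26 | 22 |
| winter | 12.0 | 30 | 30 |

(each reading ± 2 percentage points)

1. the flask that ends with the higher share of target in all that became target or isomer of the product, or "neither" when 2 percentage points or less lies between them (Sunday's / Tuesday's / neither)
2. share of target in all that became target or isomer of the product, Sunday's
3. share of target in all that became target or isomer of the product, Tuesday's

- steps that have been proposed: substrate + reagent -> intermediate + by-product; intermediate -> target; target <-> isomer of the product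

I asked first what the end state must be. Target and the isomer of the product interconvert, so a flask left long enough should hold them at their balance. The summer run's readings from 3.00 d on gave 51.2% of target in target plus isomer, and this I called the balance share s. The winter run, with 0.24 M of reagent against 0.43 M of substrate, made less product by its last reading than the summer run, yet from 5.00 d on it gave 51.1%, so I expected thermodynamic control of the split.

Then I asked how fast the balance is approached. The summer run read 57.1% at 1.04 d but 50.5% at 3.00 d, so in that run's readings the gap was gone within 1.96 d, which is far shorter than the 12 d allowed. I therefore committed to s for both flasks and to no difference between them, and I left the choice of recipe to the amount wanted.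

The forecast likewise said neither, with 51% for Sunday's and 51% for Tuesday's, reasoning of reagent and substrate that “They do not appear to change the split”.

    substrate + reagent → intermediate + by-product (k = 2.90 × 10⁻⁵ /M/s)
    intermediate → target (k = 1.50 × 10⁻⁴ /s)
    target ⇌ isomer of the product (K = 0.970, k = 2.00 × 10⁻⁵ /s)

Sunday's ended at 50.9% and Tuesday's at 50.8%, so the answer was neither, and both lay within 2 percentage points of s, 51.2%. In Sunday's at 12.0 d, with 6.7% of the substrate left, substrate had a half-life of 5.2 d by its step, while target and isomer closed half their gap to balance in 0.198 d. That is 26.3 times shorter. A neighbour of Sunday's, charged with 0.50 M of substrate, had reagent as its limiting reagent, with 0.021% of the reagent's charge left at 12.0 d, and it kept 52.0% of its substrate unconverted, yet its share stood at 50.8%, within 2 points of s.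

All runs were computed with constants of no real substance, noise included.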